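The number I want is a dose: the mean rate of log-loss of free monomer in the north-west run, scaled by the ratio of the [initiator] charges, times the flask's time.

- north-west: free monomer 1.4 M; initiator 140 mM; run made earlier
- flask: free monomer 1.4 M; initiator 70 mM; time 2.0 min

- north-west (time / s: monomer in chains / %, free monomer / %): 10.0: 14.2, 85.8; 15.0: 26.4, 73.4; 25.0: 49.2, 50.1; 40.0: 69.3, 29.9

(readings scatter by 1 percentage point)

- the average divides the monomer in chains by the number of chains begun, living and dead together
- the earlier runs do not show the number of chains; that part of a forecast is a guess
- no earlier run changes the charge of initiator; that part of a forecast is a guess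

- average number of monomer units in a chain (chains begun, living or dead) at 2.0 min
- part of the free monomer that has reacted at 2.0 min

The last north-west reading gives a mean rate of 0.0302 s⁻¹. I treat the loss as pseudo-first-order and guess that it scales with [initiator], so the flask gets 1.81. This D is my estimate of the number of e-foldings of free monomer in the flask. By this reckoning the flask keeps exp(-D) of its free monomer, so I commit to 83.6% reacted.

Is one number enough? At 10.0 s the mean leaves the north-west run 73.9% free monomer, but the reading is 85.8%, so the curve starts slower than its mean. At 25.0 s it leaves 47.0% against 50.1%, so the gap narrows. D gives no chain count, so I offer no average.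

The forecast says 87% reacted, above mine, and an average of 18, “with a wide range because chain count is a guess”.

The flask gives 82.4% reacted and an average of 30.1.

    free monomer + initiator → living end + monomer in chains (k = 0.0115 L mol⁻¹ s⁻¹)
    free monomer + living end → monomer in chains + living end, rate k2*[living end]*[free monomer] (k = 1.55 L mol⁻¹ s⁻¹)
    living end → dead end A (k = 0.0313 s⁻¹)
    initiator + monomer in chains → spent initiator B (k = 0.00414 L mol⁻¹ s⁻¹)

The flask stands 1.3 percentage points below my reckoning. The neighbour charged with 0.018 M of initiator, read at the same time, has by the same reckoning a dose of 0.466, which gives an estimate of 37.2% reacted. That neighbour reads 44.2%, with an average of 46.2.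

The numbers in the tables were generated by integration with constants of no real substance.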